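## The problem

The target (29) is a heptaphenol built on a bicyclo[3.2.1]oct-2-ene-4,8-dione. C1 is the quaternary bridgehead, C2=C3–C4(=O) the three-carbon bridge (ring A: C1, C2, C3, C4, C5, C8), C5 the second bridgehead, C6–C7 the two-carbon bridge and C8 the bridging ketone (ring B: C1, C8, C5, C6, C7). C1 and C2 also belong to a cyclopentane (ring C: C1, C2, C11, C10, C9), cis-fused through C10–C11 to an indane (ring D: C10, C11, C12 and two carbons of a 3,5-dioxygenated arene), so C1 is a spiro centre with four different carbon substituents. Eight contiguous stereocentres must be set (C1, C5, C6, C7, C9, C10, C11, C12). With ring B drawn flat, C1→C8→C5→C6→C7 clockwise and β toward the viewer, the C6 aryl is α, the C7 aryl β, C9 β and C2 α on C1, and C4 α on C5; on ring C the C9 aryl faces C8, the C10 arene and C12 face C7, and the C12 aryl is exo. The centres can be relayed (C6 sets C7, the C7 aryl sets C9 and C1, C9 and C1 set C10 and C11, the ring fusion sets C12), but C5 lies cis to the C6 aryl, against the bias of an intermolecular enolate reaction, and is best fixed by the closure of ring A itself. Fragile features are the seven phenols (carried as methyl ethers), the electron-rich arenes and styrene (acid, oxidants), the quaternary β-hydroxy ketones (retro-aldol) and every 1,3-diketone flanking a non-enolisable carbon (C1 on the way, C5 in the target), which nucleophilic base cleaves by retro-Claisen reaction. The route is made short by the C10–C11 bond shared by rings C and D: C10 is benzylic and can carry a bromide, C11=C12 can be a styrene, the C12 radical left by 5-exo attack is 4-methoxybenzylic and easily oxidised to a cation, and the arene carbon ortho to C10 has an ortho and a para oxygen, so one radical addition and one Friedel–Crafts attack close both rings.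

## Retrosynthesis

**29 from 28.** Only the seven O–CH3 bonds are cut. The heptamethyl ether 28 carries the complete skeleton and all stereocentres; the forward step needs a Lewis acid that leaves the bridgehead β-diketone and the enone intact.

**28 from 26.** The C2=C3 bond is cut as an aldol condensation, leaving a C2 ketone and an acetyl group (C3, C4) on C5. The neighbouring cut, metathesis of a C2 methylene with a C5 vinyl carbinol, would require methylenating C2 beside the less hindered C8 ketone and a C5 side chain already cis to the C6 aryl. The aldol cut avoids both: ring size selects C2, and the C4/C8 β-diketone of 26 makes C5 epimerisable, so only the epimer that can reach C2 is consumed. 26 has one ring and one fixed stereocentre fewer. The forward reaction must make the methyl carbon of an enolised β-diketone add to a neopentyl ketone and then lose water.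

**26 from 21 and 22.** The C4–C5 bond is cut as an aldol addition of acetaldehyde (22) to the C8 ketone of 21, giving 24, followed by desilylation (25) and oxidation of both carbinols. In 21 the C8 ketone has a single enolisable position. Doing the aldol before C2 is unveiled keeps the aldolate away from a C2 carbonyl.

**21 from 18 (key disconnection).** The C10–C11 and C12–arene bonds are cut together. Cutting the spiro bonds C1–C2 or C1–C9 instead would need an enolate alkylation at a secondary benzylic carbon. The chosen cut removes two rings and three stereocentres (C10, C11, C12) and leaves a cyclopentanone with two open arms on C1: a C10 benzylic bromide and an E-styrene with a silyloxy group at C2. The forward step needs 5-exo closure with chair control, oxidation of the C12 radical and arene capture of the cation.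

**18 from 16 and 2.** The C10–Br bond goes back to the carbinol 17, and the C10–aryl bond to aldehyde 16 and aryl Grignard reagent 2. C10 needs no control because it becomes a planar radical.

**16 from 10, 5 and 11.** The C9–aryl and C1–C2 bonds are cut in one operation: conjugate addition of 5 to the exocyclic enone 10 and aldol capture of the enolate by 11 give 13, which is silylated and unmasked to 16.
- This generates the C1 enolate regiospecifically; a 3,4-diarylcyclopentanone otherwise has two nearly equivalent α-carbons.
- Both new bonds are made from the face away from the C7 aryl across an E alkene, which gives the C1/C9 relationship of the target. The reversed polarity (a C10 nucleophile adding to a 4-methoxybenzylidene ketone) would give the C9 epimer.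
- C10 is an acetal carbon at this stage and carries no stereocentre that could interfere.

**10 from 4, 5 and 6.** The C1=C9 bond is cut as an aldol condensation (through 8) and the C7–aryl bond as a conjugate addition to enone 4, whose enolate is trapped by 6 on the C1 side. The forward steps need trans addition to C7 and an E-selective dehydration.

**4 from 1 and 2.** The C6–aryl bond is cut; conjugate addition anti to the silyloxy group of 1 and loss of silanol (through 3) transpose the enone and take C6 from the chiral pool.

## Roads not taken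

**Alternative 1:** Ring-closing metathesis as the strategic step. The C2=C3 bond is cut; in the forward sense the second-generation Hoveyda–Grubbs catalyst joins the vinyl carbinol on C5 and the C2 methylene of diene A1, releasing ethylene and giving the bridged allylic alcohol A2.
- *Merits.* The closure is neutral and irreversible and is well known for bridged bicycles. Here it is the better road: the chosen plan relies on an aldol condensation in which an enolised β-diketone must react at its methyl group.
- *Weak points.* A1 needs a methylene on C2 in the presence of the more accessible C8 ketone, and a C5 side chain cis to the C6 aryl, which an enolate aldol is unlikely to deliver and which cannot epimerise under metathesis conditions. The new trisubstituted alkene sits next to a quaternary carbon, and an extra oxidation follows. The strategy also says nothing about rings C and D or the spiro centre.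
- *Comparison.* The chosen plan sets against it a closure that needs no C2/C8 differentiation and no control of C5, and three fewer steps; the metathesis is kept as the fallback for step 12.

**Alternative 2:** Semipinacol ring expansion. The C1–C7 bond is cut; AgBF4 ionises the allylic bromide of cyclobutanol A3 to the C1–C2–C3 allyl cation, and the benzylic carbon C7 migrates from C8 to C1 to give the spiro ketone A4 with a C2 methylene.
- *Merits.* One stereospecific step (retention at C7) creates the quaternary centre and ring B and leaves the C2 methylene in place. In this respect it is better than a route that has to distinguish two ketones.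
- *Weak points.* A3 requires rings C and D with four stereocentres on a cyclopentene plus a strained trans-diaryl cyclobutanol. The face of the allyl cation taken by C7 (the C1 configuration) depends on the remote C9 aryl. The cation is surrounded by electron-rich arenes and can also be captured at C3. A4 still faces the C5 problem of alternative 1.
- *Comparison.* The chosen plan makes ring B in two steps from a chiral-pool enone and lets its C7 aryl direct C1 and C9. Its price is that the spiro centre is made by an intermolecular aldol of a hindered enolate.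

**Alternative 3:** Interrupted Nazarov cyclisation. The C6–C7 and C1–C2 bonds are cut; BF3·OEt2 converts dienone A5 into a pentadienyl cation, conrotatory closure forms ring B, and the tethered Z-vinylsilane attacks the oxyallyl terminus C1 to give the spiro ketone A6.
- *Merits.* It is the most convergent road: two rings and two C–C bonds in one step, the trans-diaryl unit from the E,E geometry, and C3 and C4 already attached to C2. Ring A could then be closed through C5 by an aldol, which would fix C5 by ring closure; in this it is better than the chosen plan.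
- *Weak points.* The sense of conrotation (C6/C7 relative to C9–C12) must be dictated by a remote stereocentre. A dienone with aryl groups on both termini is a stabilised, slow Nazarov substrate. The oxyallyl cation can be trapped at C5 or by an arene, and the vinylsilane can be protodesilylated. A5, with four stereocentres and a Z-vinylsilane, is long to make.
- *Comparison.* The chosen plan relays every new stereocentre from a neighbouring one and uses the known chair preference of 5-hexenyl radicals, at the cost of a more linear sequence.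

Key step: step 8

Remark: atom numbers and α/β are those defined under "The problem"; descriptors such as (1S,2R,6S,7S,9R) use these atom numbers.
Remark: C2 is carried as the 2R carbinol epimer expected from a closed aldol transition state; C2 is oxidised at step 11, so its configuration matters only for the chair of step 8, where this epimer places the silyloxy group pseudo-equatorial.
Remark: 17 and 18 are used as mixtures at C10 and 24–26 as mixtures at C4 and/or C5, because these centres become planar or equilibrate; commercial aqueous 6 is assumed to be dehydrated and distilled before use.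

## Route

Step 1
Reactants: 1 (S)-4-[(tert-butyldimethylsilyl)oxy]cyclopent-2-en-1-one; 2 (3,5-dimethoxyphenyl)magnesium chloride
Product: 4 (S)-4-(3,5-dimethoxyphenyl)cyclopent-2-en-1-one, via silyloxy ketone 3 (not isolated)
Conditions: CuBr·SMe2 (10 mol %), THF, −78 °C; NH4Cl aq.; then DBU, CH2Cl2, 0 °C
Reagents that add atoms: none
Why: Copper-catalysed conjugate addition of the aryl Grignard reagent occurs anti to the C7 silyloxy group and sets C6; DBU then expels silanolate from the C1 enolate (E1cB), so the net 1,4-addition/β-elimination transposes the enone without touching C6.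

Step 2
Reactants: 4 (S)-4-(3,5-dimethoxyphenyl)cyclopent-2-en-1-one; 5 (4-methoxyphenyl)magnesium bromide; 6 2,2-dimethoxyacetaldehyde
Product: 8 (2R,3R,4S)-4-(3,5-dimethoxyphenyl)-2-(1-hydroxy-2,2-dimethoxyethyl)-3-(4-methoxyphenyl)cyclopentan-1-one, via magnesium enolate 7 (not isolated)
Conditions: CuBr·SMe2 (10 mol %), THF, −78 → −40 °C; then 6, −78 °C; NH4Cl aq.
Reagents that add atoms: none
Why: A second copper-catalysed 1,4-addition places the aryl group on C7 trans to the C6 aryl and forms the enolate only on the C1 side, where the aldehyde is captured trans to the new aryl (three-component conjugate addition–aldol coupling). The carbinol configuration is irrelevant because the hydroxyl is eliminated next.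

Step 3
Reactants: 8 (2R,3R,4S)-4-(3,5-dimethoxyphenyl)-2-(1-hydroxy-2,2-dimethoxyethyl)-3-(4-methoxyphenyl)cyclopentan-1-one
Product: 10 (2E,3S,4S)-2-(2,2-dimethoxyethylidene)-4-(3,5-dimethoxyphenyl)-3-(4-methoxyphenyl)cyclopentan-1-one, via mesylate 9 (not isolated)
Conditions: MsCl, Et3N, CH2Cl2, 0 °C; then DBU, 25 °C
Reagents that add atoms: none
Why: Mesylation and E1cB elimination (aldol dehydration) give the conjugated enone as the thermodynamic E isomer, with C10 turned away from the carbonyl oxygen. Allylic 1,3-strain with C10 then pushes the C7 aryl into a pseudo-axial position over one face of the alkene.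

Step 4
Reactants: 10 (2E,3S,4S)-2-(2,2-dimethoxyethylidene)-4-(3,5-dimethoxyphenyl)-3-(4-methoxyphenyl)cyclopentan-1-one; 5 (4-methoxyphenyl)magnesium bromide; 11 (E)-4-methoxycinnamaldehyde
Product: 13 quaternary aldol adduct (1S,2R,6S,7S,9R) with C9 CH(4-methoxyphenyl)CH(OMe)2 and C2 CH(OH)–(E)-CH=CH(4-methoxyphenyl) on C1, via magnesium enolate 12 (not isolated)
Conditions: CuBr·SMe2 (30 mol %), THF, −40 °C; then 11, −78 °C; NH4Cl aq. at −78 °C
Reagents that add atoms: none
Why: Tandem copper-catalysed conjugate addition–aldol reaction: the aryl group adds to C9 anti to the pseudo-axial C7 aryl (sets C9), and the regiospecific tetrasubstituted enolate takes the enal by 1,2-addition at C1, again anti to the C7 aryl (sets C1). A closed Zimmerman–Traxler transition state with the styryl group equatorial sets C2; the net syn addition across the E alkene gives the C1/C9 relationship of the target.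

Step 5
Reactants: 13 quaternary aldol adduct (1S,2R,6S,7S,9R)
Product: 16 C10 aldehyde with C2 triethylsilyl ether (1S,2R,6S,7S,9R), via silyl ether acetal 14 (not isolated), via collidinium salt 15 (not isolated)
Conditions: Et3SiOTf (3 equiv), 2,4,6-collidine (4 equiv), CH2Cl2, 0 °C; then H2O
Reagents that add atoms: triethylsilyl trifluoromethanesulfonate, CC[Si](CC)(CC)OS(=O)(=O)C(F)(F)F; water, O
Why: The silyl triflate silylates the hindered C2 hydroxyl and, in the same weakly basic medium, turns the dimethyl acetal into a pyridinium salt that water hydrolyses to the aldehyde (silyl triflate/pyridine-base acetal cleavage). No protic acid is present, which protects the epimerisable α-aryl aldehyde centre C9 and the ionisable cinnamyl ether.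

Step 6
Reactants: 16 C10 aldehyde with C2 triethylsilyl ether (1S,2R,6S,7S,9R); 2 (3,5-dimethoxyphenyl)magnesium chloride
Product: 17 C10 carbinol CH(OH)(3,5-dimethoxyphenyl), C10 epimers
Conditions: THF, −78 °C; NH4Cl aq.
Reagents that add atoms: none
Why: Grignard addition to the aldehyde at low temperature should outrun both enolisation of the α-aryl aldehyde and attack on the neopentyl C8 ketone. Either C10 epimer serves because C10 becomes a radical.

Step 7
Reactants: 17 C10 carbinol, C10 epimers
Product: 18 C10 bromide CH(Br)(3,5-dimethoxyphenyl) with E-styrene and C2 triethylsilyl ether, C10 epimers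
Conditions: CBr4, PPh3, 2,6-lutidine, CH2Cl2, 0 °C; used without storage
Reagents that add atoms: carbon tetrabromide, BrC(Br)(Br)Br
Why: Appel bromination of the secondary benzylic alcohol under buffered conditions. The meta methoxy groups do not stabilise a C10 cation, which favours substitution over ionisation, and the C10 configuration is immaterial.

Step 8
Reactants: 18 C10 bromide, C10 epimers
Product: 21 tetracyclic spiro ketone with rings C and D closed and C2 triethylsilyl ether, via C12 radical 19 (not isolated), via C12 cation 20 (not isolated)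
Conditions: fac-Ir(ppy)3 (1 mol %), 2,6-lutidine (2 equiv), MeCN, blue LEDs (455 nm), 25 °C, degassed
Reagents that add atoms: none
Why: Photoexcited fac-Ir(ppy)3 transfers an electron to the C–Br bond of 18 (dissociative reduction), giving bromide and the C10 benzylic radical. Ring C closes by 5-exo-trig addition of C10 to C11 through a chair-like transition state in which the C9 aryl, the C2 silyloxy group and the C7 branch of the spiro centre are pseudo-equatorial, so the C10 aryl ends trans to the C9 aryl and cis to the new C11–C12 bond (C10 and C11 controlled by C9, C1 and C2). The 4-methoxybenzylic C12 radical 19 is oxidised by tetravalent iridium to cation 20, which regenerates the catalyst and makes the sequence redox-neutral (radical–polar crossover). Ring D closes by a five-membered Friedel–Crafts cyclialkylation at the arene carbon ortho to C10, activated by one ortho and one para methoxy group, and 2,6-lutidine takes up the HBr. C12 is set here: the tether enforces the cis ring fusion and the 4-methoxyphenyl group turns to the convex face, anti to C2. The step needs 5-exo attack at C11 rather than 6-endo attack at C12, which the C2 silyl ether secures by keeping the styrene electron-rich and unconjugated to a carbonyl, and it needs arene capture of the cation, secured by the proximity of the arene (capture by bromide would only re-ionise). The closest known reaction type is the photoredox atom-transfer/radical–polar crossover addition of activated and benzylic halides to styrenes with nucleophilic trapping of the benzylic cation.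

Step 9
Reactants: 21 tetracyclic spiro ketone; 22 acetaldehyde
Product: 24 C5 (1-hydroxyethyl) ketone, C4/C5 epimers, via lithium enolate 23 (not isolated)
Conditions: LiN(iPr)2, THF, −78 °C; then CH3CHO, −78 °C; NH4Cl aq.
Reagents that add atoms: none
Why: The C8 ketone has one enolisable position (C5), so a single lithium enolate forms and adds to acetaldehyde (aldol addition). C4 and C5 need no control: C4 is oxidised and C5 becomes epimerisable.

Step 10
Reactants: 24 C5 (1-hydroxyethyl) ketone
Product: 25 C2,C4-diol
Conditions: HF·pyridine, pyridine, THF, 0 → 25 °C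
Reagents that add atoms: none
Why: Fluoride cleavage of the triethylsilyl ether under buffered, slightly acidic conditions, which should not cause retro-aldol cleavage of the β-hydroxy ketone.

Step 11
Reactants: 25 C2,C4-diol
Product: 26 triketone (C2 and C8 ketones, acetyl group on C5)
Conditions: Dess–Martin periodinane, NaHCO3, CH2Cl2, 25 °C
Reagents that add atoms: none
Why: Dess–Martin oxidation of both secondary alcohols. The resulting C4/C8 β-diketone makes C5 configurationally labile through its enol.

Step 12
Reactants: 26 triketone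
Product: 28 heptamethyl ether of the target, via bridged ketol 27 (not isolated)
Conditions: pyrrolidine (0.5 equiv), AcOH (0.5 equiv), 4 Å molecular sieves, toluene, 60 °C
Reagents that add atoms: none
Why: Amine/acid-catalysed intramolecular aldol condensation of the Hajos–Parrish type: the acetyl methyl C3 adds to the C2 ketone (6-enolendo-exo-trig), the only carbonyl a six-membered ring can reach, and the ketol loses water (E1cB) to the C2=C3 enone. Only the C5 epimer with the acetyl group cis to C2 can cyclise; because C5 equilibrates through the enol, both epimers should drain into 28, where C5 is a non-enolisable bridgehead of the required configuration.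

Step 13
Reactants: 28 heptamethyl ether of the target
Product: 29 CNP0407321.1
Conditions: BBr3 (excess), CH2Cl2, −78 → 25 °C; then MeOH, H2O
Reagents that add atoms: none
Why: Lewis acid cleavage of the seven aryl methyl ethers with BBr3. The conditions avoid the nucleophilic base that would open the bridgehead β-diketone by retro-Claisen reaction.

## Compound list

1 | (S)-4-[(tert-butyldimethylsilyl)oxy]cyclopent-2-en-1-one | O=C1C=C[C@@H](O[Si](C)(C)C(C)(C)C)C1 | starting material
2 | (3,5-dimethoxyphenyl)magnesium chloride | COc1cc(OC)cc([Mg]Cl)c1 | starting material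
3 | (3R,4S)-4-[(tert-butyldimethylsilyl)oxy]-3-(3,5-dimethoxyphenyl)cyclopentan-1-one | O=C1C[C@H](c2cc(OC)cc(OC)c2)[C@@H](O[Si](C)(C)C(C)(C)C)C1 | intermediate
4 | (S)-4-(3,5-dimethoxyphenyl)cyclopent-2-en-1-one | O=C1C[C@H](c2cc(OC)cc(OC)c2)C=C1 | intermediate
5 | (4-methoxyphenyl)magnesium bromide | COc1ccc([Mg]Br)cc1 | starting material
6 | 2,2-dimethoxyacetaldehyde | COC(OC)C=O | starting material
7 | bromomagnesium C1–C8 enolate of trans-3-(3,5-dimethoxyphenyl)-4-(4-methoxyphenyl)cyclopentanone (C6 aryl α, C7 aryl β) | Br[Mg]OC1=C[C@H](c2ccc(OC)cc2)[C@@H](c2cc(OC)cc(OC)c2)C1 | intermediate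
8 | (2R,3R,4S)-4-(3,5-dimethoxyphenyl)-2-(1-hydroxy-2,2-dimethoxyethyl)-3-(4-methoxyphenyl)cyclopentan-1-one (all-trans ring, carbinol epimers) | O=C1C[C@H](c2cc(OC)cc(OC)c2)[C@@H](c2ccc(OC)cc2)[C@@H]1C(O)C(OC)OC | intermediate
9 | methanesulfonate of 8 | O=C1C[C@H](c2cc(OC)cc(OC)c2)[C@@H](c2ccc(OC)cc2)[C@@H]1C(OS(C)(=O)=O)C(OC)OC | intermediate
10 | (2E,3S,4S)-2-(2,2-dimethoxyethylidene)-4-(3,5-dimethoxyphenyl)-3-(4-methoxyphenyl)cyclopentan-1-one | O=C1C[C@H](c2cc(OC)cc(OC)c2)[C@@H](c2ccc(OC)cc2)/C1=C\C(OC)OC | intermediate
11 | (E)-3-(4-methoxyphenyl)prop-2-enal (4-methoxycinnamaldehyde) | COc1ccc(/C=C/C=O)cc1 | starting material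
12 | bromomagnesium C1–C8 enolate carrying the (9R)-CH(4-methoxyphenyl)CH(OMe)2 group on C1 (C6 aryl α, C7 aryl β) | Br[Mg]OC1=C([C@@H](c2ccc(OC)cc2)C(OC)OC)[C@H](c2ccc(OC)cc2)[C@@H](c2cc(OC)cc(OC)c2)C1 | intermediate
13 | (2S,3S,4S)-4-(3,5-dimethoxyphenyl)-2-[(1R)-2,2-dimethoxy-1-(4-methoxyphenyl)ethyl]-2-[(1R,2E)-1-hydroxy-3-(4-methoxyphenyl)prop-2-en-1-yl]-3-(4-methoxyphenyl)cyclopentan-1-one; (1S,2R,6S,7S,9R) | COc1ccc(/C=C/[C@@H](O)[C@]2([C@@H](c3ccc(OC)cc3)C(OC)OC)C(=O)C[C@H](c3cc(OC)cc(OC)c3)[C@H]2c2ccc(OC)cc2)cc1 | intermediate
14 | C2 triethylsilyl ether of 13 | COc1ccc(/C=C/[C@@H](O[Si](CC)(CC)CC)[C@]2([C@@H](c3ccc(OC)cc3)C(OC)OC)C(=O)C[C@H](c3cc(OC)cc(OC)c3)[C@H]2c2ccc(OC)cc2)cc1 | intermediate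
15 | 2,4,6-trimethylpyridinium triflate in which C10 of 14 is CH(OMe)(N-collidinium) | COc1ccc(/C=C/[C@@H](O[Si](CC)(CC)CC)[C@]2([C@@H](c3ccc(OC)cc3)C(OC)[n+]3c(C)cc(C)cc3C)C(=O)C[C@H](c3cc(OC)cc(OC)c3)[C@H]2c2ccc(OC)cc2)cc1.[O-]S(=O)(=O)C(F)(F)F | intermediate
16 | C10 aldehyde with C2 triethylsilyl ether; (1S,2R,6S,7S,9R) | COc1ccc(/C=C/[C@@H](O[Si](CC)(CC)CC)[C@]2([C@@H](c3ccc(OC)cc3)C=O)C(=O)C[C@H](c3cc(OC)cc(OC)c3)[C@H]2c2ccc(OC)cc2)cc1 | intermediate
17 | C10 carbinol CH(OH)(3,5-dimethoxyphenyl); (1S,2R,6S,7S,9R), C10 epimers | COc1ccc(/C=C/[C@@H](O[Si](CC)(CC)CC)[C@]2([C@@H](c3ccc(OC)cc3)C(O)c3cc(OC)cc(OC)c3)C(=O)C[C@H](c3cc(OC)cc(OC)c3)[C@H]2c2ccc(OC)cc2)cc1 | intermediate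
18 | C10 bromide CH(Br)(3,5-dimethoxyphenyl) with E-styrene on C2; (1S,2R,6S,7S,9R), C10 epimers | COc1ccc(/C=C/[C@@H](O[Si](CC)(CC)CC)[C@]2([C@@H](c3ccc(OC)cc3)C(Br)c3cc(OC)cc(OC)c3)C(=O)C[C@H](c3cc(OC)cc(OC)c3)[C@H]2c2ccc(OC)cc2)cc1 | intermediate
19 | ring-C-closed C12 (4-methoxybenzylic) radical; C10 aryl trans to C9 aryl, C10–H and C11–H cis, C2 silyloxy trans to C12 | CC[Si](CC)(CC)O[C@@H]1[C@@H]([CH]c2ccc(OC)cc2)[C@@H](c2cc(OC)cc(OC)c2)[C@H](c2ccc(OC)cc2)[C@]12C(=O)C[C@H](c1cc(OC)cc(OC)c1)[C@H]2c1ccc(OC)cc1 | intermediate
20 | ring-C-closed C12 cation, configured as 19 | CC[Si](CC)(CC)O[C@@H]1[C@@H]([CH+]c2ccc(OC)cc2)[C@@H](c2cc(OC)cc(OC)c2)[C@H](c2ccc(OC)cc2)[C@]12C(=O)C[C@H](c1cc(OC)cc(OC)c1)[C@H]2c1ccc(OC)cc1 | intermediate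
21 | tetracyclic spiro ketone (C8 ketone, C5 methylene): C1, C6, C7, C9–C12 as in the target, C12 4-methoxyphenyl exo, C2 OSiEt3 on the ring C face turned to C8 (trans to C12) | CC[Si](CC)(CC)O[C@@H]2[C@H]3[C@H](c4ccc(OC)cc4)c4c(OC)cc(OC)cc4[C@H]3[C@H](c3ccc(OC)cc3)[C@]23C(=O)C[C@H](c1cc(OC)cc(OC)c1)[C@H]3c1ccc(OC)cc1 | intermediate
22 | acetaldehyde | CC=O | starting material
23 | lithium C5–C8 enolate of 21 | CC[Si](CC)(CC)O[C@@H]2[C@H]3[C@H](c4ccc(OC)cc4)c4c(OC)cc(OC)cc4[C@H]3[C@H](c3ccc(OC)cc3)[C@]23C(O[Li])=C[C@H](c1cc(OC)cc(OC)c1)[C@H]3c1ccc(OC)cc1 | intermediate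
24 | 21 carrying CH(OH)CH3 on C5 (C4/C5 epimers) | CC[Si](CC)(CC)O[C@@H]2[C@H]3[C@H](c4ccc(OC)cc4)c4c(OC)cc(OC)cc4[C@H]3[C@H](c3ccc(OC)cc3)[C@]23C(=O)C(C(C)O)[C@H](c1cc(OC)cc(OC)c1)[C@H]3c1ccc(OC)cc1 | intermediate
25 | C2,C4-diol (desilylated 24) | O[C@@H]2[C@H]3[C@H](c4ccc(OC)cc4)c4c(OC)cc(OC)cc4[C@H]3[C@H](c3ccc(OC)cc3)[C@]23C(=O)C(C(C)O)[C@H](c1cc(OC)cc(OC)c1)[C@H]3c1ccc(OC)cc1 | intermediate
26 | triketone: C2 and C8 ketones, acetyl (C3, C4) on C5; C5 labile | O=C2[C@H]3[C@H](c4ccc(OC)cc4)c4c(OC)cc(OC)cc4[C@H]3[C@H](c3ccc(OC)cc3)[C@]23C(=O)C(C(C)=O)[C@H](c1cc(OC)cc(OC)c1)[C@H]3c1ccc(OC)cc1 | intermediate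
27 | bridged ketol: ring A closed, tertiary OH on C2 (C3 on the ring C face turned to C8), C4 and C8 ketones | O=C1C[C@]2(O)[C@H]3[C@H](c4ccc(OC)cc4)c4c(OC)cc(OC)cc4[C@H]3[C@H](c3ccc(OC)cc3)[C@]23C(=O)[C@H]1[C@H](c1cc(OC)cc(OC)c1)[C@H]3c1ccc(OC)cc1 | intermediate
28 | heptamethyl ether of the target | O=C1C=C2[C@H]3[C@H](c4ccc(OC)cc4)c4c(OC)cc(OC)cc4[C@H]3[C@H](c3ccc(OC)cc3)[C@]23C(=O)[C@H]1[C@H](c1cc(OC)cc(OC)c1)[C@H]3c1ccc(OC)cc1 | intermediate
29 | CNP0407321.1: bicyclo[3.2.1]oct-2-ene-4,8-dione spiro-fused to the cyclopenta-indane, configured as described under "The problem" | O=C1C=C2[C@H]3[C@H](c4ccc(O)cc4)c4c(O)cc(O)cc4[C@H]3[C@H](c3ccc(O)cc3)[C@]23C(=O)[C@H]1[C@H](c1cc(O)cc(O)c1)[C@H]3c1ccc(O)cc1 | target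

## Step count and least certain steps

Total: 13 steps. Longest linear sequence: 13 steps (from 1).

**Step 8 (key step).** Electron transfer to the unactivated secondary benzylic bromide may be slow, so that ionic loss of HBr toward the C9=C10 stilbene or premature reduction of the C10 radical competes. The 5-exo closure of a stabilised benzylic radical may also be slow or reversible. The fallback separates the two ring closures. Setting out from 18, a copper-catalysed atom-transfer radical cyclisation (CuBr with tris(2-pyridylmethyl)amine, toluene, 60 °C; the chemistry by which 1-arylethyl bromides add to styrenes) should give the ring-C-closed C12 bromide F1. AgOTf with 2,6-di-tert-butylpyridine in CH2Cl2 at −40 °C then ionises the 4-methoxybenzylic bromide and the Friedel–Crafts closure returns the route to 21.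

**Step 12.** The enolised β-diketone may be a poor source of the C3 nucleophile and the neopentyl C2 ketone a poor electrophile, so the aldol addition may be slow. Amine-induced retro-Claisen opening of the C2/C8 diketone or a competing aldol from C11 may intervene. The fallback closes ring A by metathesis and sets out from 21.
- HF·pyridine gives the C2 alcohol F2, and Dess–Martin periodinane the C2,C8-dione F3.
- LiN(iPr)2 and Me3SiCl at −78 °C deprotonate the C5 methylene and mask C8 as the trimethylsilyl enol ether F4, so that Cp2TiMe2 (toluene, 70 °C) methylenates only C2 and gives the methylene silyl enol ether F5.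
- MeLi regenerates the lithium enolate, and acrolein gives the C5 1-hydroxyallyl ketone F6. Only the C5 epimer drawn (side chain cis to C2) can cyclise; the other is returned by base equilibration of its silyl ether.
- The second-generation Hoveyda–Grubbs catalyst (toluene, 80 °C) closes the bridged allylic alcohol F7, and Dess–Martin oxidation returns the route to 28.

**Step 4.** Facial selectivity at C9 may be poor if the enone is not cleanly E or the C7 aryl is not firmly pseudo-axial. 1,2-Addition of the Grignard reagent and retro-aldol loss of the congested aldolate may lower the return. The fallback decouples the two bond formations. Setting out from 10, the copper-catalysed addition of 5 is run with Me3SiCl, which accelerates the 1,4-addition and allows isolation and purification of the trimethylsilyl enol ether F8. MeLi (THF, 0 °C) then releases the lithium enolate free of copper and magnesium salts, and its aldol addition to 11 at −78 °C through the same closed transition state returns the route to 13.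

**Step 7.** Substitution at the hindered benzylic carbon may be overtaken by elimination toward the stilbene, by 1,2-aryl shift through participation of the C9 4-methoxyphenyl group, or by participation of the C8 carbonyl oxygen. The fallback avoids the halide and sets out from 17.
- Acylation with 3,5-bis(trifluoromethyl)benzoyl chloride gives the C10 benzoate F9.
- Reductive photoredox C–O cleavage ([Ir(ppy)2(dtbbpy)]PF6, iPr2NEt, H2O, MeCN, blue LEDs) generates the same C10 radical, which closes ring C and is reduced to the C12-methylene compound F10.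
- DDQ (CH2Cl2, 0 °C) removes hydride from the 4-methoxybenzylic C12–H2, and the cation closes ring D, returning the route to 21.

**Step 13.** The Lewis acid may activate the C4 enone carbonyl toward Friedel–Crafts attack by the C6 resorcinol ring, HBr may add to the enone, and cleavage of seven ethers may stall. The fallback changes the order of events. Setting out from 26, BBr3 is applied at the triketone stage, where no enone is present, to give the heptaphenol triketone F11. The pyrrolidine/AcOH closure of ring A is then run on the free phenol and returns the route to 29.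

## Further compounds

F1 | step 8 | ring-C-closed C12 bromide (atom-transfer product; C12 epimers) | CC[Si](CC)(CC)O[C@@H]1[C@@H](C(Br)c2ccc(OC)cc2)[C@@H](c2cc(OC)cc(OC)c2)[C@H](c2ccc(OC)cc2)[C@]12C(=O)C[C@H](c1cc(OC)cc(OC)c1)[C@H]2c1ccc(OC)cc1
F2 | step 12 | C2 alcohol (desilylated 21) | O[C@@H]2[C@H]3[C@H](c4ccc(OC)cc4)c4c(OC)cc(OC)cc4[C@H]3[C@H](c3ccc(OC)cc3)[C@]23C(=O)C[C@H](c1cc(OC)cc(OC)c1)[C@H]3c1ccc(OC)cc1
F3 | step 12 | C2,C8-dione | O=C2[C@H]3[C@H](c4ccc(OC)cc4)c4c(OC)cc(OC)cc4[C@H]3[C@H](c3ccc(OC)cc3)[C@]23C(=O)C[C@H](c1cc(OC)cc(OC)c1)[C@H]3c1ccc(OC)cc1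
F4 | step 12 | C2 ketone with C8 trimethylsilyl enol ether (C5=C8) | O=C2[C@H]3[C@H](c4ccc(OC)cc4)c4c(OC)cc(OC)cc4[C@H]3[C@H](c3ccc(OC)cc3)[C@]23C(O[Si](C)(C)C)=C[C@H](c1cc(OC)cc(OC)c1)[C@H]3c1ccc(OC)cc1
F5 | step 12 | C2 methylene compound with C8 trimethylsilyl enol ether | C=C2[C@H]3[C@H](c4ccc(OC)cc4)c4c(OC)cc(OC)cc4[C@H]3[C@H](c3ccc(OC)cc3)[C@]23C(O[Si](C)(C)C)=C[C@H](c1cc(OC)cc(OC)c1)[C@H]3c1ccc(OC)cc1
F6 | step 12 | C2 methylene C8 ketone with 1-hydroxyallyl group on C5 (cis to C2; C4 epimers) | C=C2[C@H]3[C@H](c4ccc(OC)cc4)c4c(OC)cc(OC)cc4[C@H]3[C@H](c3ccc(OC)cc3)[C@]23C(=O)[C@H](C(O)C=C)[C@H](c1cc(OC)cc(OC)c1)[C@H]3c1ccc(OC)cc1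
F7 | step 12 | bridged C4 allylic alcohol (C4 epimers) | OC1C=C2[C@H]3[C@H](c4ccc(OC)cc4)c4c(OC)cc(OC)cc4[C@H]3[C@H](c3ccc(OC)cc3)[C@]23C(=O)[C@H]1[C@H](c1cc(OC)cc(OC)c1)[C@H]3c1ccc(OC)cc1
F8 | step 4 | C1–C8 trimethylsilyl enol ether carrying the (9R) side chain on C1 | C[Si](C)(C)OC1=C([C@@H](c2ccc(OC)cc2)C(OC)OC)[C@H](c2ccc(OC)cc2)[C@@H](c2cc(OC)cc(OC)c2)C1
F9 | step 7 | C10 3,5-bis(trifluoromethyl)benzoate of 17 | COc1ccc(/C=C/[C@@H](O[Si](CC)(CC)CC)[C@]2([C@@H](c3ccc(OC)cc3)C(OC(=O)c3cc(C(F)(F)F)cc(C(F)(F)F)c3)c3cc(OC)cc(OC)c3)C(=O)C[C@H](c3cc(OC)cc(OC)c3)[C@H]2c2ccc(OC)cc2)cc1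
F10 | step 7 | ring-C-closed compound with C12 methylene (4-methoxybenzyl on C11) | CC[Si](CC)(CC)O[C@@H]1[C@@H](Cc2ccc(OC)cc2)[C@@H](c2cc(OC)cc(OC)c2)[C@H](c2ccc(OC)cc2)[C@]12C(=O)C[C@H](c1cc(OC)cc(OC)c1)[C@H]2c1ccc(OC)cc1
F11 | step 13 | heptaphenol triketone (demethylated 26) | O=C2[C@H]3[C@H](c4ccc(O)cc4)c4c(O)cc(O)cc4[C@H]3[C@H](c3ccc(O)cc3)[C@]23C(=O)C(C(C)=O)[C@H](c1cc(O)cc(O)c1)[C@H]3c1ccc(O)cc1
A1 | alternative 1 | C2 methylene spiro ketone with C5 vinyl carbinol (metathesis substrate) | C=C2[C@H]3[C@H](c4ccc(OC)cc4)c4c(OC)cc(OC)cc4[C@H]3[C@H](c3ccc(OC)cc3)[C@]23C(=O)[C@H]([C@H](O)C=C)[C@H](c1cc(OC)cc(OC)c1)[C@H]3c1ccc(OC)cc1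
A2 | alternative 1 | bridged C4 allylic alcohol (C4 carbinol of 28) | O[C@@H]1C=C2[C@H]3[C@H](c4ccc(OC)cc4)c4c(OC)cc(OC)cc4[C@H]3[C@H](c3ccc(OC)cc3)[C@]23C(=O)[C@H]1[C@H](c1cc(OC)cc(OC)c1)[C@H]3c1ccc(OC)cc1
A3 | alternative 2 | cyclobutanol on C8 attached to the C1=C2 cyclopentene with C3 bromomethyl (carbinol configuration immaterial) | BrCC2=C(C5(O)C[C@H](c6cc(OC)cc(OC)c6)[C@H]5c5ccc(OC)cc5)[C@@H](c3ccc(OC)cc3)[C@@H]3c4cc(OC)cc(OC)c4[C@@H](c4ccc(OC)cc4)[C@H]23
A4 | alternative 2 | spiro[4.4]nonanone with C2 exocyclic methylene | C=C2[C@H]3[C@H](c4ccc(OC)cc4)c4c(OC)cc(OC)cc4[C@H]3[C@H](c3ccc(OC)cc3)[C@]23C(=O)C[C@H](c1cc(OC)cc(OC)c1)[C@H]3c1ccc(OC)cc1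
A5 | alternative 3 | E,E cross-conjugated dienone with indane-tethered Z-vinylsilane | COc1ccc(/C=C(/C(=O)/C=C/c2cc(OC)cc(OC)c2)[C@@H](c2ccc(OC)cc2)[C@@H]2c3cc(OC)cc(OC)c3[C@@H](c3ccc(OC)cc3)[C@@H]2/C(=C/CO[Si](C)(C)C(C)(C)C)[Si](C)(C)C)cc1
A6 | alternative 3 | spiro[4.4]nonanone with Z-allylic silyl ether on the C2 alkene | CC(C)(C)[Si](C)(C)OC/C=C2/[C@H]3[C@H](c4ccc(OC)cc4)c4c(OC)cc(OC)cc4[C@H]3[C@H](c3ccc(OC)cc3)[C@]23C(=O)C[C@H](c1cc(OC)cc(OC)c1)[C@H]3c1ccc(OC)cc1
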